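I counted turnovers.

| setting | east | south-west | south | autumn | dusk | summer |
|---|---|---|---|---|---|---|
| starting material | 0.070 M | 0.070 M | 0.14 M | 0.070 M | 0.070 M | 0.070 M |
| second substrate | 0.070 M | 0.070 M | 0.070 M | 0.0700 M | 0.0700 M | 0.0700 M |
| free enzyme | 2.5 µM | 10 µM | 5.1 µM | 5.1 µM | 5.1 µM | 5.1 µM |
| temperature | −5 °C | 28 °C | −5 °C | 40 °C | −20 °C | 10 °C |
| remark | run made earlier | run made earlier | run made earlier |  |  |  |
| time |  |  |  | 8.0 h | 8.0 h | 8.0 h |

| run | time / h | target / % | starting material / % |
|---|---|---|---|
| east | 6.00 | 0 | 98.5 |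
| east | 10.0 | 0.1 | 96.8 |
| east | 20.0 | 0 | 93.1 |
| east | 30.0 | 0.2 | 89.6 |
| east | 50.0 | 0.9 | 83.9 |
| east | 72.0 | 0.4 | 78.5 |
| south-west | 1.33 | 1.4 | 89.5 |
| south-west | 2.00 | 3.4 | 84.6 |
| south-west | 4.00 | 7.6 | 71.7 |
| south-west | 5.00 | 9.1 | 68.5 |
| south-west | 10.0 | 18.4 | 47.6 |
| south-west | 15.0 | 26.1 | 34.9 |
| south | 6.00 | 0 | 96.2 |
| south | 20.0 | 0.1 | 87.0 |
| south | 40.0 | 0.5 | 76.5 |
| south | 60.0 | 0.4 | 68.5 |
| south | 72.0 | 0.2 | 65.3 |

(readings scatter by 0.5 percentage points)

1. the flask with the highest amount of target, in percent of the starting material charged ("all alike" if they lie within 1.5 percentage points) (autumn / dusk / summer / all alike)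
2. final target, as a percentage of the starting material charged, in autumn
3. final target, as a percentage of the starting material charged, in dusk
4. final target, as a percentage of the starting material charged, in summer



- By 72.0 h the east run showed 0.4% target, far less than the 21.5% of the charge no longer present as starting material, so I took starting material as no measure of target and read the target column instead.
- In the south-west run target climbed steadily to 26.1% at 15.0 h, and I divided that pace by c(free enzyme) to get the turnover frequency, the target made per enzyme per hour, which came to 122 h⁻¹.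
- At −5 °C target lay close to the scatter of 0.5 percentage points, so I pooled the last two readings of the east run into a rough frequency of 2.98 h⁻¹, and the Arrhenius law through these two frequencies gave an apparent activation energy of 75.5 kJ mol⁻¹, a reading as faint as the readings under it.
- From this I made the fill time, c(starting material) charged divided by the frequency times c(free enzyme), which is the time the steady pace needs to make target equal to the whole charge; for autumn it came to 35.5 h, for summer to 766 h and for dusk to 34200 h.
- Dividing 8.0 h by each fill time, I reckoned 22.5% target in autumn, 1.04% in summer and 0.0234% in dusk, a reckoning that assumed a steady pace over the whole time.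
- The forecast named autumn, with 20% there, 0.02% in dusk and 0.5% in summer, holding autumn down since the slowing “hints at enzyme decay, which would be faster”, and its summer figure lay below mine.
- Autumn gave 23.4%, summer 1.05% and dusk 0.0163%, so autumn held the most.

    free enzyme → unfolded enzyme (k = 0.00187 h⁻¹, Ea = 214 kJ mol⁻¹)
    starting material + free enzyme ⇌ first complex (K = 43.5 M⁻¹, k = 2.04 × 10⁶ M⁻¹ h⁻¹, Ea = 49.0 kJ mol⁻¹, ΔH = −19.0 kJ mol⁻¹)
    first complex → loaded enzyme + first product (k = 1150 h⁻¹, Ea = 84.0 kJ mol⁻¹)
    second substrate + loaded enzyme ⇌ second complex (K = 33.0 M⁻¹, k = 4.78 × 10⁶ M⁻¹ h⁻¹, Ea = 44.0 kJ mol⁻¹, ΔH = 5.00 kJ mol⁻¹)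
    second complex → free enzyme + target (k = 1440 h⁻¹, Ea = 77.0 kJ mol⁻¹)
    2 starting material → self-condensation product (k = 1.11 M⁻¹ h⁻¹, Ea = 58.0 kJ mol⁻¹)
    second substrate + first complex → spent catalyst (k = 0.101 M⁻¹ h⁻¹, Ea = 72.0 kJ mol⁻¹)
    (constants at 40 °C)

- In autumn the first half-life of starting material by self-condensation alone at the charged amount was 6.44 h, shorter than my fill time of 35.5 h, and at 8.00 h autumn held 45.0% self-condensation product beside 23.4% target.
- For a repeat of autumn at 55 °C my fill time came to 9.44 h, so the steady pace promised 84.7%, and that flask ended with 2.67% starting material and 52.0% target.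

The readings were generated by integration for an exercise; scatter was added.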